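**Retrosynthetic overview**
1. 8 ⇒ 6 + 7: the aryl–alkenyl bond is made last by a base-free Stille coupling, so the enolisable stereocentre never meets a base.
2. 6 ⇒ 3 + 4: the key C(=O)–CH(CH3)OAr bond. The formyl carbon of 4 acts as an acyl anion (enaminol 5 on a chiral triazolylidene). Vinyl ether 3 acts as a masked acetaldehyde oxocarbenium. Both carbons are normally electrophilic; the ether bond is already in place and the (R) centre is set in this step.
3. 3 ⇒ 1 + 2: O-vinylation of the phenol.
4. No ring is formed. Ring A (trimethoxyphenyl) and ring B (dimethoxyphenoxy) are bought intact.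

**Assumption:** the target stereocentre is (R) by CIP analysis of the given SMILES. The sense of induction in step 2 rests on a transition-state model only, so the choice between the equally available enantiomers of the cis triazolium chloride (Cc1cc(C)c(c(C)c1)-[n+]1cn2c(n1)COC1Cc3ccccc3C12.[Cl-]) is to be settled on the first run. Compounds 1, 2, 4, 7 and the salt are taken as catalogue items.

**Step 1**
Reactants: 1 4-bromo-2,6-dimethoxyphenol; 2 vinyl acetate
Product: 3 5-bromo-2-(ethenyloxy)-1,3-dimethoxybenzene
Conditions: [Ir(cod)Cl]2 (1 mol %), Na2CO3 (0.6 equiv), 2 (2 equiv), toluene, 100 °C, Ar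
Reagents that add atoms: none
Why: Iridium-catalysed transfer vinylation (the phenol adds to coordinated vinyl acetate, acetate leaves and is neutralised by Na2CO3) is established for electron-rich phenols, the aryl bromide is inert to the monovalent iridium catalyst, and no stereocentre is formed.

**Step 2**
Reactants: 3 5-bromo-2-(ethenyloxy)-1,3-dimethoxybenzene; 4 3,4,5-trimethoxybenzaldehyde
Product: 6 (R)-2-(4-bromo-2,6-dimethoxyphenoxy)-1-(3,4,5-trimethoxyphenyl)propan-1-one, via Breslow enaminol 5 (not isolated)
Conditions: cis-2-(2,4,6-trimethylphenyl)-5a,10b-dihydro-4H,6H-indeno[2,1-b][1,2,4]triazolo[4,3-d][1,4]oxazin-2-ium chloride (20 mol %, as a single enantiomer, whichever gives (R)-6), CsOAc (20 mol %), 4 (1.5 equiv), 4 Å MS, toluene (1 M), 70 °C, Ar; recrystallise 6 to constant ee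
Reagents that add atoms: none
Why: Proposed new method: intermolecular enantioselective carbene-catalysed hydroacylation of an aryl vinyl ether. The triazolylidene turns the formyl carbon of 4 into the nucleophilic enaminol 5 (acyl anion equivalent); its O–H proton goes to the electron-rich terminal CH2 of 3 while its carbon bonds to the emerging oxocarbenium carbon in an asynchronous five-centre, ene-like transition state, so only the branched ketone can form, and collapse of the adduct releases the carbene. The di-ortho-substituted ring B is twisted out of conjugation, which makes the ether oxygen a better donor and the alkene a better proton acceptor. The (R) centre is set in this C–C bond formation: the indane wall closes one face of 5, and the bulky aryloxy group sits under the developing azolium ring, away from the mesityl methyls. Homo-benzoin of 4 is reversible, and the CsOAc/AcOH pair is too weak to enolise 6. Closest known reaction types are intramolecular carbene-catalysed hydroacylation of enol ethers and of unactivated alkenes (the latter highly enantioselective with this catalyst family), intermolecular hydroacylation of cyclopropenes and styrenes, and acetate-buffered asymmetric cross-aza-benzoin reactions that preserve an α-heteroatom stereocentre.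

**Step 3**
Reactants: 6 (R)-2-(4-bromo-2,6-dimethoxyphenoxy)-1-(3,4,5-trimethoxyphenyl)propan-1-one; 7 (E)-3-(tributylstannyl)prop-2-en-1-ol
Product: 8 (R)-2-{4-[(E)-3-hydroxyprop-1-en-1-yl]-2,6-dimethoxyphenoxy}-1-(3,4,5-trimethoxyphenyl)propan-1-one (CNP0171423.1)
Conditions: Pd(PPh3)4 (5 mol %), 7 (1.2 equiv), toluene, 100 °C, Ar
Reagents that add atoms: none
Why: In this Stille cross-coupling zerovalent palladium inserts into the unhindered C–Br bond and the alkenyl group transfers from tin with retention of the E geometry, while the neutral base-free medium tolerates the ketone and free hydroxyl and leaves the (R) centre untouched.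

**Compound list**
1 | 4-bromo-2,6-dimethoxyphenol | COc1cc(Br)cc(OC)c1O | starting material
2 | vinyl acetate | C=COC(C)=O | starting material
3 | 5-bromo-2-(ethenyloxy)-1,3-dimethoxybenzene (aryl vinyl ether of 1) | C=COc1c(OC)cc(Br)cc1OC | intermediate
4 | 3,4,5-trimethoxybenzaldehyde | COc1cc(C=O)cc(OC)c1OC | starting material
5 | Breslow enaminol: adduct of 4 with the cis triazolylidene (written, like its salt, without absolute configuration), drawn with OH syn to N-mesityl; gives the carbene back on forming 6 | O/C(c1cc(OC)c(OC)c(OC)c1)=C1\N(c2c(C)cc(C)cc2C)N=C2COC3Cc4ccccc4C3N12 | intermediate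
6 | (R)-2-(4-bromo-2,6-dimethoxyphenoxy)-1-(3,4,5-trimethoxyphenyl)propan-1-one | COc1cc(C(=O)[C@@H](C)Oc2c(OC)cc(Br)cc2OC)cc(OC)c1OC | intermediate
7 | (E)-3-(tributylstannyl)prop-2-en-1-ol | CCCC[Sn](CCCC)(CCCC)/C=C/CO | starting material
8 | (R)-2-{4-[(E)-3-hydroxyprop-1-en-1-yl]-2,6-dimethoxyphenoxy}-1-(3,4,5-trimethoxyphenyl)propan-1-one | COc1cc(C(=O)[C@@H](C)Oc2c(OC)cc(/C=C/CO)cc2OC)cc(OC)c1OC | target

**Total step count:** 3. **Longest linear sequence:** 3 (1 → 3 → 6 → 8).

**Steps most likely to fail**

Step 2 is the highest risk. The intermolecular reaction has no precedent, and it could suffer from a low rate, alkylation of the carbene, or modest ee. The fallback sets out from 4 and comes back to the route at 6. It keeps the acyl anion logic but hands it to an enzyme, and the ether bond is made afterwards. Benzoylformate decarboxylase from Pseudomonas putida (thiamine diphosphate, MgSO4, KH2PO4/K2HPO4 buffer pH 7 with 20 % DMSO, 30 °C) couples 4 as donor with acetaldehyde as acceptor. This gives (S)-2-hydroxy-1-(3,4,5-trimethoxyphenyl)propan-1-one F1. Mitsunobu etherification of F1 with phenol 1 (PPh3, DIAD, toluene, 0 °C to rt) inverts the carbinol centre and delivers (R)-6.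

Step 1 may fail because the di-ortho-substituted phenol could be vinylated slowly or O-acetylated instead. The fallback sets out from 1 and comes back at 3, replacing metal-catalysed vinyl transfer by alkylation and elimination. Compound 1 and excess 1,2-dibromoethane (K2CO3, acetone, reflux) give 5-bromo-2-(2-bromoethoxy)-1,3-dimethoxybenzene F2. KOt-Bu (THF, 0 °C to rt) then removes HBr by E2 elimination to give 3.

Step 3 may fail through slow oxidative addition of the electron-rich bromide, erosion of ee on prolonged heating, or tin residues. The fallback sets out from 3 and comes back at 8, building the side chain before any stereocentre exists. Heck reaction of 3 with ethyl acrylate (Pd(OAc)2, P(o-tol)3, K2CO3, DMF, 100 °C) gives ethyl (E)-3-[4-(ethenyloxy)-3,5-dimethoxyphenyl]prop-2-enoate F3. Reduction with i-Bu2AlH (CH2Cl2, −78 °C, aqueous potassium sodium tartrate work-up) gives (E)-3-[4-(ethenyloxy)-3,5-dimethoxyphenyl]prop-2-en-1-ol F4. Hydroacylation of F4 with 4 under the conditions of step 2 (again through 5) gives 8 directly, so nothing follows the stereocentre-forming step.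

**Further compounds**
F1 | step 2 | (S)-2-hydroxy-1-(3,4,5-trimethoxyphenyl)propan-1-one | COc1cc(C(=O)[C@H](C)O)cc(OC)c1OC
F2 | step 1 | 5-bromo-2-(2-bromoethoxy)-1,3-dimethoxybenzene | COc1cc(Br)cc(OC)c1OCCBr
F3 | step 3 | ethyl (E)-3-[4-(ethenyloxy)-3,5-dimethoxyphenyl]prop-2-enoate | CCOC(=O)/C=C/c1cc(OC)c(OC=C)c(OC)c1
F4 | step 3 | (E)-3-[4-(ethenyloxy)-3,5-dimethoxyphenyl]prop-2-en-1-ol | OC/C=C/c1cc(OC)c(OC=C)c(OC)c1
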